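**Retrosynthetic overview**
- The target acid is traced back through O-acetylation and desilylation to a silyl-protected cinnamic acid, which comes from the benzaldehyde by Knoevenagel–Doebner condensation and, before that, from a methyl benzoate by reduction and re-oxidation.
- The strategy rests on the benzene ring: C4 (OMe) lies between C3 (octadienyl chain) and C5–H and is para to C1 (the acrylic acid carbon). Ring bonds C2–C3 and C4–C5 are disconnected, so that C1, C2, C5, C6 and the carboxyl carbon come from methyl coumalate, and C3, C4 and the methoxy group from the methyl trimethylsilyl ketene acetal of the chain ester.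
- The chain ester comes from cross-metathesis (prenyl terminus), Brown allylation (sets the only stereocentre, R) and a Wittig reaction of methyl 4-oxobutanoate that fixes the (E)-trisubstituted alkene.
- Ring order: the benzene ring is the only ring and is formed in step 6 by [4+2] cycloaddition, loss of CO2 and aromatisation; the stereocentre is set earlier and is a spectator.

Key step: step 6

Assumption: the ketene acetal is used as a mixture of C1=C2 isomers, because this geometry and all ring stereocentres of the cycloadduct are erased on aromatisation.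

**Step 1**
Reactants: 1 methyl 4-oxobutanoate; 2 2-(triphenylphosphoranylidene)propanal
Product: 3 methyl (4E)-5-methyl-6-oxohex-4-enoate
Conditions: PhMe, 90 °C
Reagents that add atoms: none
Why: Wittig olefination with the stabilised formyl ylide is selective for the aliphatic aldehyde over the ester and over the less electrophilic enal product, and stabilised ylides should give the (E)-trisubstituted alkene.

**Step 2**
Reactants: 3 methyl (4E)-5-methyl-6-oxohex-4-enoate
Product: 5 methyl (4E,6R)-6-hydroxy-5-methylnona-4,8-dienoate, via borinate ester 4 (not isolated)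
Conditions: (+)-Ipc2BOMe, CH2=CHCH2MgBr, Et2O, −78 → 23 °C; then 3, −78 °C; NaBO3·4H2O, THF/H2O, 23 °C
Reagents that add atoms: allylmagnesium bromide, C=CC[Mg]Br (its allyl group is passed on through B-allyldiisopinocampheylborane, C=CCB([C@H]1C[C@H]2C[C@@H]([C@@H]1C)C2(C)C)[C@H]1C[C@H]2C[C@@H]([C@@H]1C)C2(C)C, formed in the flask from (+)-Ipc2BOMe, COB([C@H]1C[C@H]2C[C@@H]([C@@H]1C)C2(C)C)[C@H]1C[C@H]2C[C@@H]([C@@H]1C)C2(C)C)
Why: Brown asymmetric allylboration, in which the allylborane carrying isopinocampheyl groups from (−)-α-pinene transfers allyl through a chair transition state to the Re face of the enal and so should set C6 as R (the sense known for this reagent with aryl and alkenyl aldehydes), while the methyl ester is inert at −78 °C and survives the mild perborate work-up.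

**Step 3**
Reactants: 5 methyl (4E,6R)-6-hydroxy-5-methylnona-4,8-dienoate
Product: 6 methyl (4E,6R)-6-[(tert-butyldimethylsilyl)oxy]-5-methylnona-4,8-dienoate
Conditions: TBSCl, imidazole, DMF, 23 °C
Reagents that add atoms: tert-butyldimethylsilyl chloride, CC(C)(C)[Si](C)(C)Cl
Why: Imidazole-promoted silylation of the secondary allylic alcohol masks the hydroxyl for the later enolisation and hydride reduction without touching the C6–O bond.

**Step 4**
Reactants: 6 methyl (4E,6R)-6-[(tert-butyldimethylsilyl)oxy]-5-methylnona-4,8-dienoate; 7 2-methyl-2-butene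
Product: 8 methyl (4E,6R)-6-[(tert-butyldimethylsilyl)oxy]-5,9-dimethyldeca-4,8-dienoate
Conditions: second-generation Grubbs catalyst (5 mol %), 2-methyl-2-butene/CH2Cl2, 40 °C, sealed tube
Reagents that add atoms: none
Why: Olefin cross-metathesis exchanges the terminal methylene for an isopropylidene group, and the trisubstituted C4=C5 alkene next to the silyloxy-bearing carbon is too hindered to enter the catalytic cycle.

**Step 5**
Reactants: 8 methyl (4E,6R)-6-[(tert-butyldimethylsilyl)oxy]-5,9-dimethyldeca-4,8-dienoate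
Product: 10 (4E,6R)-6-[(tert-butyldimethylsilyl)oxy]-1-methoxy-5,9-dimethyl-1-[(trimethylsilyl)oxy]deca-1,4,8-triene, via lithium enolate 9 (not isolated)
Conditions: LiN(iPr)2, THF, −78 °C; Me3SiCl, −78 → 0 °C; pentane, filtration under Ar, used crude
Reagents that add atoms: chlorotrimethylsilane, C[Si](C)(C)Cl
Why: Kinetic deprotonation of the only acidic C–H (ester α-carbon) and O-silylation of the lithium enolate is the standard silyl ketene acetal synthesis, and the silyl ether and both alkenes are inert to the amide base.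

**Step 6**
Reactants: 10 (4E,6R)-6-[(tert-butyldimethylsilyl)oxy]-1-methoxy-5,9-dimethyl-1-[(trimethylsilyl)oxy]deca-1,4,8-triene; 11 methyl coumalate
Product: 14 methyl 3-[(2E,4R)-4-[(tert-butyldimethylsilyl)oxy]-3,7-dimethylocta-2,6-dien-1-yl]-4-methoxybenzoate, via bicyclic lactone 12 (not isolated), via cyclohexadiene 13 (not isolated)
Conditions: 10 (1.5 equiv), iPr2NEt (0.2 equiv), PhMe, 100 °C, sealed tube
Reagents that add atoms: none
Why: The electron-poor 2-pyrone 11 serves as the diene (C3 to C6) and the electron-rich ketene acetal 10 as the dienophile in an inverse-electron-demand Diels–Alder reaction, the reaction type by which coumalates and ketene acetals or enol ethers are turned into para-alkoxybenzoates. The benzene ring is closed by this intermolecular [4+2] cycloaddition (bonds pyrone C6 to the chain-bearing carbon and pyrone C3 to the acetal carbon), which gives the bridged 2-oxabicyclo[2.2.2]octenone 12; retro-[4+2] loss of CO2 opens the bridge to cyclohexadiene 13, and 1,2-elimination of Me3SiOH across the two former ketene acetal carbons aromatises it. No lasting stereocentre is formed, since the ring stereocentres of 12 and 13 are erased on aromatisation, and the carbinol centre and both chain alkenes are spectators under these neutral thermal conditions. The step needs regioselectivity, which matched polarisation should secure: the nucleophilic carbon of 10 pairs with pyrone C6, the acyloxy-substituted acrylate carbon activated by the C5 ester, so that the chain ends up meta and the methoxy group para to the ester. It also needs loss of silanol and not of methanol from the mixed ketal of 13; this is favoured because silanolate is the better leaving group in a base-assisted elimination of the ring hydrogen that the ester acidifies through the diene, which is why the hindered amine and strict exclusion of acid and moisture are specified.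

**Step 7**
Reactants: 14 methyl 3-[(2E,4R)-4-[(tert-butyldimethylsilyl)oxy]-3,7-dimethylocta-2,6-dien-1-yl]-4-methoxybenzoate
Product: 15 {3-[(2E,4R)-4-[(tert-butyldimethylsilyl)oxy]-3,7-dimethylocta-2,6-dien-1-yl]-4-methoxyphenyl}methanol
Conditions: iBu2AlH (2.5 equiv), CH2Cl2, −78 → 0 °C; aq. potassium sodium tartrate
Reagents that add atoms: none
Why: Hydride reduction of the aryl ester with iBu2AlH should stop cleanly at the benzylic alcohol and leaves the silyl ether, the aryl methyl ether and the alkenes untouched.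

**Step 8**
Reactants: 15 {3-[(2E,4R)-4-[(tert-butyldimethylsilyl)oxy]-3,7-dimethylocta-2,6-dien-1-yl]-4-methoxyphenyl}methanol
Product: 16 3-[(2E,4R)-4-[(tert-butyldimethylsilyl)oxy]-3,7-dimethylocta-2,6-dien-1-yl]-4-methoxybenzaldehyde
Conditions: MnO2 (activated, excess), CH2Cl2, 23 °C
Reagents that add atoms: none
Why: MnO2 oxidation is selective for benzylic alcohols, stops at the aldehyde and does not attack the doubly activated ring-CH2 or the alkenes.

**Step 9**
Reactants: 16 3-[(2E,4R)-4-[(tert-butyldimethylsilyl)oxy]-3,7-dimethylocta-2,6-dien-1-yl]-4-methoxybenzaldehyde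
Product: 18 (2E)-3-{3-[(2E,4R)-4-[(tert-butyldimethylsilyl)oxy]-3,7-dimethylocta-2,6-dien-1-yl]-4-methoxyphenyl}prop-2-enoic acid, via arylidenemalonic acid 17 (not isolated)
Conditions: malonic acid, pyridine, piperidine (0.1 equiv), 90 °C
Reagents that add atoms: malonic acid, OC(=O)CC(=O)O
Why: Knoevenagel–Doebner condensation, in which amine-catalysed condensation with malonic acid is followed by decarboxylation in pyridine, should give the (E)-cinnamic acid directly, and the silyl ether and skipped diene tolerate the weakly basic medium.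

**Step 10**
Reactants: 18 (2E)-3-{3-[(2E,4R)-4-[(tert-butyldimethylsilyl)oxy]-3,7-dimethylocta-2,6-dien-1-yl]-4-methoxyphenyl}prop-2-enoic acid
Product: 19 (2E)-3-{3-[(2E,4R)-4-hydroxy-3,7-dimethylocta-2,6-dien-1-yl]-4-methoxyphenyl}prop-2-enoic acid
Conditions: Bu4NF (3 equiv), THF, 0 → 40 °C; aq. NH4Cl
Reagents that add atoms: none
Why: Fluoride-induced desilylation cleaves only the Si–O bond, so the R configuration is retained, and the buffered work-up returns the carboxylic acid without ionising the allylic alcohol.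

**Step 11**
Reactants: 19 (2E)-3-{3-[(2E,4R)-4-hydroxy-3,7-dimethylocta-2,6-dien-1-yl]-4-methoxyphenyl}prop-2-enoic acid
Product: 21 (2E)-3-{3-[(2E,4R)-4-acetoxy-3,7-dimethylocta-2,6-dien-1-yl]-4-methoxyphenyl}prop-2-enoic acid (CNP0206859.1), via mixed anhydride 20 (not isolated)
Conditions: Ac2O (3 equiv), pyridine, DMAP (5 mol %), CH2Cl2, 0 → 23 °C; then H2O/THF, 23 °C
Reagents that add atoms: acetic anhydride, CC(=O)OC(C)=O
Why: DMAP-catalysed O-acylation esterifies the secondary allylic alcohol with retention (the C–O bond is not broken), and the mixed acetic anhydride formed at the carboxyl group is hydrolysed back to the free acid by the aqueous quench.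

**Compound list**
1 | methyl 4-oxobutanoate | COC(=O)CCC=O | starting material
2 | 2-(triphenylphosphoranylidene)propanal | CC(C=O)=P(c1ccccc1)(c1ccccc1)c1ccccc1 | starting material
3 | methyl (4E)-5-methyl-6-oxohex-4-enoate | COC(=O)CC/C=C(\C)C=O | intermediate
4 | methyl (4E,6R)-6-[(diisopinocampheylboryl)oxy]-5-methylnona-4,8-dienoate (isopinocampheyl groups from (−)-α-pinene) | COC(=O)CC/C=C(\C)[C@@H](CC=C)OB([C@H]1C[C@H]2C[C@@H]([C@@H]1C)C2(C)C)[C@H]1C[C@H]2C[C@@H]([C@@H]1C)C2(C)C | intermediate
5 | methyl (4E,6R)-6-hydroxy-5-methylnona-4,8-dienoate | COC(=O)CC/C=C(\C)[C@@H](CC=C)O | intermediate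
6 | methyl (4E,6R)-6-[(tert-butyldimethylsilyl)oxy]-5-methylnona-4,8-dienoate | COC(=O)CC/C=C(\C)[C@@H](CC=C)O[Si](C)(C)C(C)(C)C | intermediate
7 | 2-methyl-2-butene | CC=C(C)C | starting material
8 | methyl (4E,6R)-6-[(tert-butyldimethylsilyl)oxy]-5,9-dimethyldeca-4,8-dienoate | COC(=O)CC/C=C(\C)[C@@H](CC=C(C)C)O[Si](C)(C)C(C)(C)C | intermediate
9 | lithium enolate of 8 | [Li+].COC([O-])=CC/C=C(\C)[C@@H](CC=C(C)C)O[Si](C)(C)C(C)(C)C | intermediate
10 | (4E,6R)-6-[(tert-butyldimethylsilyl)oxy]-1-methoxy-5,9-dimethyl-1-[(trimethylsilyl)oxy]deca-1,4,8-triene (methyl trimethylsilyl ketene acetal of 8, C1=C2 geometry mixed) | COC(O[Si](C)(C)C)=CC/C=C(\C)[C@@H](CC=C(C)C)O[Si](C)(C)C(C)(C)C | intermediate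
11 | methyl coumalate (methyl 2-oxo-2H-pyran-5-carboxylate) | COC(=O)C1=COC(=O)C=C1 | starting material
12 | methyl 7-[(2E,4R)-4-[(tert-butyldimethylsilyl)oxy]-3,7-dimethylocta-2,6-dien-1-yl]-8-methoxy-3-oxo-8-[(trimethylsilyl)oxy]-2-oxabicyclo[2.2.2]oct-5-ene-6-carboxylate (ring stereocentres mixed) | COC(=O)C1=CC2C(=O)OC1C(C/C=C(\C)[C@@H](CC=C(C)C)O[Si](C)(C)C(C)(C)C)C2(OC)O[Si](C)(C)C | intermediate
13 | methyl 3-[(2E,4R)-4-[(tert-butyldimethylsilyl)oxy]-3,7-dimethylocta-2,6-dien-1-yl]-4-methoxy-4-[(trimethylsilyl)oxy]cyclohexa-1,5-diene-1-carboxylate (ring stereocentres mixed) | COC(=O)C1=CC(C/C=C(\C)[C@@H](CC=C(C)C)O[Si](C)(C)C(C)(C)C)C(OC)(O[Si](C)(C)C)C=C1 | intermediate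
14 | methyl 3-[(2E,4R)-4-[(tert-butyldimethylsilyl)oxy]-3,7-dimethylocta-2,6-dien-1-yl]-4-methoxybenzoate | COC(=O)c1ccc(OC)c(C/C=C(\C)[C@@H](CC=C(C)C)O[Si](C)(C)C(C)(C)C)c1 | intermediate
15 | {3-[(2E,4R)-4-[(tert-butyldimethylsilyl)oxy]-3,7-dimethylocta-2,6-dien-1-yl]-4-methoxyphenyl}methanol | OCc1ccc(OC)c(C/C=C(\C)[C@@H](CC=C(C)C)O[Si](C)(C)C(C)(C)C)c1 | intermediate
16 | 3-[(2E,4R)-4-[(tert-butyldimethylsilyl)oxy]-3,7-dimethylocta-2,6-dien-1-yl]-4-methoxybenzaldehyde | O=Cc1ccc(OC)c(C/C=C(\C)[C@@H](CC=C(C)C)O[Si](C)(C)C(C)(C)C)c1 | intermediate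
17 | 2-{3-[(2E,4R)-4-[(tert-butyldimethylsilyl)oxy]-3,7-dimethylocta-2,6-dien-1-yl]-4-methoxybenzylidene}malonic acid | OC(=O)C(=Cc1ccc(OC)c(C/C=C(\C)[C@@H](CC=C(C)C)O[Si](C)(C)C(C)(C)C)c1)C(=O)O | intermediate
18 | (2E)-3-{3-[(2E,4R)-4-[(tert-butyldimethylsilyl)oxy]-3,7-dimethylocta-2,6-dien-1-yl]-4-methoxyphenyl}prop-2-enoic acid | OC(=O)/C=C/c1ccc(OC)c(C/C=C(\C)[C@@H](CC=C(C)C)O[Si](C)(C)C(C)(C)C)c1 | intermediate
19 | (2E)-3-{3-[(2E,4R)-4-hydroxy-3,7-dimethylocta-2,6-dien-1-yl]-4-methoxyphenyl}prop-2-enoic acid | OC(=O)/C=C/c1ccc(OC)c(C/C=C(\C)[C@@H](CC=C(C)C)O)c1 | intermediate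
20 | acetic (2E)-3-{3-[(2E,4R)-4-acetoxy-3,7-dimethylocta-2,6-dien-1-yl]-4-methoxyphenyl}prop-2-enoic anhydride | CC(=O)OC(=O)/C=C/c1ccc(OC)c(C/C=C(\C)[C@@H](CC=C(C)C)OC(C)=O)c1 | intermediate
21 | (2E)-3-{3-[(2E,4R)-4-acetoxy-3,7-dimethylocta-2,6-dien-1-yl]-4-methoxyphenyl}prop-2-enoic acid (CNP0206859.1) | COc1ccc(/C=C/C(=O)O)cc1C/C=C(\C)[C@@H](CC=C(C)C)OC(C)=O | target

**Step count**
Total: 11 steps. Longest linear sequence: 11 steps (1 → 21); methyl coumalate 11 enters at step 6.

**Steps most likely to fail**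

Step 6. The mixed silyl methyl ketal of 13 may expel methanol instead of silanol, or be hydrolysed by adventitious water, so that the ring oxygen ends up silylated or free instead of methylated. Silyl transfer after conjugate addition may also compete with ring closure. The fallback sets out from 10 and 11 and returns at 14. The cycloaddition is run as before and the crude mixture is not separated. Its by-product, methyl 3-[(2E,4R)-4-[(tert-butyldimethylsilyl)oxy]-3,7-dimethylocta-2,6-dien-1-yl]-4-[(trimethylsilyl)oxy]benzoate F1, is cleaved with K2CO3 in MeOH at 23 °C, which spares the alkyl silyl ether, to give methyl 3-[(2E,4R)-4-[(tert-butyldimethylsilyl)oxy]-3,7-dimethylocta-2,6-dien-1-yl]-4-hydroxybenzoate F2. Williamson methylation of the whole mixture (MeI, K2CO3, acetone, 50 °C) then converges both elimination modes on 14.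

Step 5. C-silylation may compete with O-silylation, and the trimethylsilyl ketene acetal may be hydrolysed back to 8 during salt removal and transfer. The fallback sets out from 8 and returns at 14. The enolate 9 is trapped with TBSCl in THF/DMPU at −78 °C to give (4E,6R)-1,6-bis[(tert-butyldimethylsilyl)oxy]-1-methoxy-5,9-dimethyldeca-1,4,8-triene F3, which survives aqueous work-up and can be purified. It is heated with 11 as in step 6 and should pass through the corresponding bicyclic lactone, methyl 7-[(2E,4R)-4-[(tert-butyldimethylsilyl)oxy]-3,7-dimethylocta-2,6-dien-1-yl]-8-[(tert-butyldimethylsilyl)oxy]-8-methoxy-3-oxo-2-oxabicyclo[2.2.2]oct-5-ene-6-carboxylate F4, and the cyclohexadiene, methyl 3-[(2E,4R)-4-[(tert-butyldimethylsilyl)oxy]-3,7-dimethylocta-2,6-dien-1-yl]-4-[(tert-butyldimethylsilyl)oxy]-4-methoxycyclohexa-1,5-diene-1-carboxylate F5. Loss of tert-butyldimethylsilanol then gives 14.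

Step 2. Facial discrimination in the allyl transfer to the α-branched enal may be incomplete, and the ester may be partly hydrolysed during oxidative removal of boron. The fallback sets out from 3 and returns at 5. A catalytic Keck allylation is used instead: (R)-BINOL (10 mol %), Ti(OiPr)4, 4 Å molecular sieves, CH2=CHCH2SnBu3, CH2Cl2, −20 °C. The (R)-ligand should deliver allyl to the same Re face and form methyl (4E,6R)-5-methyl-6-[(tributylstannyl)oxy]nona-4,8-dienoate F6, which aqueous KF cleaves to 5 with no oxidative work-up.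

**Further compounds**
F1 | step 6 | methyl 3-[(2E,4R)-4-[(tert-butyldimethylsilyl)oxy]-3,7-dimethylocta-2,6-dien-1-yl]-4-[(trimethylsilyl)oxy]benzoate | COC(=O)c1ccc(O[Si](C)(C)C)c(C/C=C(\C)[C@@H](CC=C(C)C)O[Si](C)(C)C(C)(C)C)c1
F2 | step 6 | methyl 3-[(2E,4R)-4-[(tert-butyldimethylsilyl)oxy]-3,7-dimethylocta-2,6-dien-1-yl]-4-hydroxybenzoate | COC(=O)c1ccc(O)c(C/C=C(\C)[C@@H](CC=C(C)C)O[Si](C)(C)C(C)(C)C)c1
F3 | step 5 | (4E,6R)-1,6-bis[(tert-butyldimethylsilyl)oxy]-1-methoxy-5,9-dimethyldeca-1,4,8-triene | COC(O[Si](C)(C)C(C)(C)C)=CC/C=C(\C)[C@@H](CC=C(C)C)O[Si](C)(C)C(C)(C)C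
F4 | step 5 | methyl 7-[(2E,4R)-4-[(tert-butyldimethylsilyl)oxy]-3,7-dimethylocta-2,6-dien-1-yl]-8-[(tert-butyldimethylsilyl)oxy]-8-methoxy-3-oxo-2-oxabicyclo[2.2.2]oct-5-ene-6-carboxylate | COC(=O)C1=CC2C(=O)OC1C(C/C=C(\C)[C@@H](CC=C(C)C)O[Si](C)(C)C(C)(C)C)C2(OC)O[Si](C)(C)C(C)(C)C
F5 | step 5 | methyl 3-[(2E,4R)-4-[(tert-butyldimethylsilyl)oxy]-3,7-dimethylocta-2,6-dien-1-yl]-4-[(tert-butyldimethylsilyl)oxy]-4-methoxycyclohexa-1,5-diene-1-carboxylate | COC(=O)C1=CC(C/C=C(\C)[C@@H](CC=C(C)C)O[Si](C)(C)C(C)(C)C)C(OC)(O[Si](C)(C)C(C)(C)C)C=C1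
F6 | step 2 | methyl (4E,6R)-5-methyl-6-[(tributylstannyl)oxy]nona-4,8-dienoate | COC(=O)CC/C=C(\C)[C@@H](CC=C)O[Sn](CCCC)(CCCC)CCCC
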